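The route relays one carbinol stereocentre around the seven-membered ring. An Eschenmoser–Claisen rearrangement of (S)-cyclohept-2-en-1-ol replaces the C5–O bond by the C7–C11 bond (suprafacial, so C7 is fixed), shifts the olefin to C5=C6 and installs the C11–C12 amide (numbering below). It exploits the target's cis O6/C11 pair on the cycloheptane, a latent γ-lactone (O6–C12). The amide delivers O6 by iodolactonisation; the cis-fused lactone then steers C11 methylation, anti cuprate addition at C5 and trans allylation at C1 (cyclopentene by metathesis), and after C9 oxygenation it is opened to the C12 carbinol. The precursor is a monocyclic allylic alcohol from meso cycloheptene oxide.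

Key step: step 2

Numbering used for all compounds: C1 and C5 are the ring-fusion carbons, C2–C3=C4(CH3) the cyclopentene, C6 the carbinol carbon, C7 the side-chain-bearing carbon, C8, C9 (acetoxy-bearing) and C10 (methylene-bearing) complete the seven-membered ring; the side chain is C11 (methyl-bearing), C12 (acetoxy-bearing), C13, C14=C15. β is the face of H-5, O6, C11 and C2; α is the face of H-1, C4 and the C9 oxygen.

Assumption: the lithium amide of (S)-2-(pyrrolidin-1-ylmethyl)pyrrolidine desymmetrises cycloheptene oxide in the same sense as cyclohexene oxide, giving the (S)-allylic alcohol; if the sense were opposite, the (R)-diamine would be used with no other change.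

Step 1
Reactants: 1 cycloheptene oxide
Product: 2 (S)-cyclohept-2-en-1-ol
Conditions: (S)-2-(pyrrolidin-1-ylmethyl)pyrrolidine (20 mol%), LDA, DBU, THF, 0 °C → rt; H2O
Reagents that add atoms: none
Why: Enantiotopic syn β-deprotonation of the meso epoxide by the chiral lithium amide (base-mediated epoxide-to-allylic-alcohol rearrangement, catalytic in the diamine) desymmetrises 1 and sets the carbinol centre (future C5) as S.

Step 2
Reactants: 2 (S)-cyclohept-2-en-1-ol
Product: 4 2-[(1S)-cyclohept-2-en-1-yl]-N,N-dimethylacetamide, via ketene N,O-acetal 3 (not isolated)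
Conditions: MeC(OMe)2NMe2, xylene, 140 °C (MeOH distilled off)
Reagents that add atoms: N,N-dimethylacetamide dimethyl acetal, CC(OC)(OC)N(C)C
Why: Alcohol exchange on the amide acetal and loss of methanol give ketene N,O-acetal 3, which undergoes a concerted suprafacial [3,3] shift; the closest known reaction type is the Eschenmoser–Claisen rearrangement of cycloalk-2-enols. No ring is closed: the C5–O bond is exchanged for the C7–C11 bond and the olefin moves to C5=C6. The only new stereocentre, C7, is controlled by the carbinol configuration, because the endocyclic cis olefin lets the ketene acetal carbon reach C7 only on the face from which oxygen departs, so chair and boat arrangements give the same (S) centre. The selectivity needed is complete 1,3-chirality transfer without ionisation, which the neutral thermal conditions and the single available allylic terminus secure. The step also plants the C11–C12 amide that later delivers O6 and directs C11, C5 and C1.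

Step 3
Reactants: 4 2-[(1S)-cyclohept-2-en-1-yl]-N,N-dimethylacetamide
Product: 6 cis-fused iodolactone (8-iodo-octahydro-2H-cyclohepta[b]furan-2-one; O6 and C11 β, iodine at C5 α), via iminium ether iodide 5 (not isolated)
Conditions: I2, THF/H2O (1:1), rt, dark; aq. NaHCO3/Na2S2O3
Reagents that add atoms: iodine, II; water, O
Why: The iodonium ion on C5=C6 is captured 5-exo by the amide oxygen (iodolactonisation of a γ,δ-unsaturated tertiary amide, the iminium ether being hydrolysed in situ), and since the tether reaches C6 only on the face bearing C11, O6 is set cis to C11 with iodine anti at C5.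

Step 4
Reactants: 6 cis-fused iodolactone
Product: 7 cis-fused allylic lactone (3,3a,4,5,6,8a-hexahydro-2H-cyclohepta[b]furan-2-one; C1=C5 olefin)
Conditions: DBU, toluene, 110 °C
Reagents that add atoms: none
Why: E2 dehydroiodination needs an anti-periplanar hydrogen, which C1 offers and C6 does not (H-6 is syn to iodine), so the C1=C5 olefin should form without touching C6 or C7.

Step 5
Reactants: 7 cis-fused allylic lactone
Product: 9 (11S)-11-methyl allylic lactone (methyl cis to H-7, trans to C8), via lithium enolate 8 (not isolated)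
Conditions: LDA, THF, −78 °C; MeI, −78 → −40 °C
Reagents that add atoms: iodomethane, CI
Why: The lactone enolate is methylated on its convex face, anti to the C7–C8 bond (trans alkylation of a β-substituted γ-butyrolactone enolate), which sets C11.

Step 6
Reactants: 9 (11S)-11-methyl allylic lactone
Product: 10 enone lactone (C10 ketone conjugated with C1=C5; γ-acyloxy enone)
Conditions: CrO3, 3,5-dimethylpyrazole, CH2Cl2, −20 °C
Reagents that add atoms: chromium trioxide, O=[Cr](=O)=O
Why: Allylic oxidation with the chromium trioxide–dimethylpyrazole complex should take the unhindered allylic methylene C10 and not the acyloxy-deactivated methine C6.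

Step 7
Reactants: 10 enone lactone
Product: 12 1β-allyl-5α-isopropenyl-10-oxo lactone (allyl and isopropenyl trans), via lithium enolate 11 (not isolated)
Conditions: (CH2=C(CH3))2CuLi [from 2-lithiopropene and CuI], Et2O/THF, −78 °C; allyl iodide, HMPA, −78 → −30 °C; aq. NH4Cl
Reagents that add atoms: lithium di(prop-1-en-2-yl)cuprate, [Li+].C=C(C)[Cu-]C(C)=C; allyl iodide, C=CCI
Why: Conjugate addition of the alkenyl cuprate occurs anti to the γ-oxygen and the lactone ring (sets C5), and the enolate is allylated trans to the new C5 substituent (sets C1; conjugate addition–enolate alkylation).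

Step 8
Reactants: 12 1β-allyl-5α-isopropenyl-10-oxo lactone
Product: 13 tricyclic keto lactone (trans-fused hydroazulen-10-one with C3=C4(CH3) and the 6,12-lactone)
Conditions: Grubbs II (5 mol%), CH2Cl2, 40 °C
Reagents that add atoms: none
Why: Ring-closing metathesis of the allyl and isopropenyl groups forms the trisubstituted C3=C4 cyclopentene with an unambiguous olefin position and leaves the trans ring fusion untouched.

Step 9
Reactants: 13 tricyclic keto lactone
Product: 15 9α-hydroxy-10-oxo lactone, via potassium enolate 14 (not isolated)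
Conditions: KHMDS, THF, −78 °C; 3-phenyl-2-(phenylsulfonyl)oxaziridine, −78 °C; AcOH
Reagents that add atoms: 3-phenyl-2-(phenylsulfonyl)oxaziridine, O=S(=O)(c1ccccc1)N1OC1c1ccccc1
Why: Kinetic deprotonation at the methylene C9 (not the ring-fusion methine C1) followed by oxaziridine enolate hydroxylation should occur on the α-face, anti to the β-oriented lactone arm at C7 and C2 at C1, which sets C9.

Step 10
Reactants: 15 9α-hydroxy-10-oxo lactone
Product: 16 9α-hydroxy-10-methylene lactone
Conditions: Zn, CH2Br2, TiCl4 (pre-formed reagent), THF/CH2Cl2, 0 °C → rt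
Reagents that add atoms: dibromomethane, BrCBr
Why: The non-basic Takai–Lombardo zinc–titanium methylenation converts the hindered, enolisable ketone into the exocyclic methylene without epimerising C1 or C9 and leaves the lactone alone.

Step 11
Reactants: 16 9α-hydroxy-10-methylene lactone
Product: 17 lactol (C12 hemiacetal, anomer mixture)
Conditions: DIBAL-H (3 equiv), CH2Cl2, −78 °C; Rochelle salt
Reagents that add atoms: none
Why: DIBAL-H at low temperature stops at the aluminium hemiacetal of the γ-lactone (lactone-to-lactol reduction), the extra equivalents covering the free C9 hydroxyl.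

Step 12
Reactants: 17 lactol
Product: 18 allyl triol (6β,9α,12-triol with CH2CH=CH2 on C12; 12S)
Conditions: (−)-Ipc2B(allyl), Et2O, −78 °C → rt; NaOH, H2O2
Reagents that add atoms: (−)-B-allyldiisopinocampheylborane, C=CCB([C@@H]1C[C@@H]2C[C@H]([C@H]1C)C2(C)C)[C@@H]1C[C@@H]2C[C@H]([C@H]1C)C2(C)C
Why: The lactol reacts through its hydroxy aldehyde form in a Brown allylboration (chair transition state), where si-face delivery by the (−)-Ipc reagent coincides with the Felkin preference of the α-methyl aldehyde and sets C12 (S), syn to the C11 methyl.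

Step 13
Reactants: 18 allyl triol
Product: 19 prenyl triol (9,12-dideacetyl target)
Conditions: 2-methylbut-2-ene (excess), Grubbs II (5 mol%), CH2Cl2, 40 °C
Reagents that add atoms: 2-methylbut-2-ene, CC=C(C)C
Why: Olefin cross-metathesis of the monosubstituted terminal alkene with excess 2-methylbut-2-ene installs the prenyl terminus, the 1,1-disubstituted exocyclic methylene and the trisubstituted ring olefin being unreactive.

Step 14
Reactants: 19 prenyl triol
Product: 20 target, [(3aS,4R,5S,7R,8aR)-5-[(2S,3S)-3-acetyloxy-6-methylhept-5-en-2-yl]-4-hydroxy-3-methyl-8-methylidene-1,3a,4,5,6,7,8,8a-octahydroazulen-7-yl] acetate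
Conditions: Ac2O (2.5 equiv), pyridine, CH2Cl2, 0 °C → rt
Reagents that add atoms: acetic anhydride, CC(=O)OC(C)=O
Why: Acylation should distinguish the hydroxyls by steric access: the allylic C9 and the acyclic C12 alcohols are acetylated, whereas the C6 hydroxyl, flanked by two tertiary carbons and syn to the side chain, stays free without DMAP.

Compound list
1 | cycloheptene oxide (meso 8-oxabicyclo[5.1.0]octane) | C1CC[C@H]2O[C@H]2CC1 | starting material
2 | (S)-cyclohept-2-en-1-ol | O[C@@H]1C=CCCCC1 | intermediate
3 | 1-[(1S)-cyclohept-2-en-1-yl]oxy-N,N-dimethylethen-1-amine (ketene N,O-acetal) | C=C(N(C)C)O[C@@H]1C=CCCCC1 | intermediate (not isolated)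
4 | 2-[(1S)-cyclohept-2-en-1-yl]-N,N-dimethylacetamide | CN(C)C(=O)C[C@H]1C=CCCCC1 | intermediate
5 | iminium ether iodide of the iodolactone (C12=NMe2+, O6–C12 ring closed, 5α-iodo) | I[C@@H]1CCCC[C@H]2CC(=[N+](C)C)O[C@@H]12.[I-] | intermediate (not isolated)
6 | cis-fused iodolactone, 8-iodo-octahydro-2H-cyclohepta[b]furan-2-one (O6 and C11 β, iodine at C5 α) | I[C@@H]1CCCC[C@H]2CC(=O)O[C@@H]12 | intermediate
7 | cis-fused allylic lactone, 3,3a,4,5,6,8a-hexahydro-2H-cyclohepta[b]furan-2-one (C1=C5) | O=C1C[C@@H]2CCCC=C[C@@H]2O1 | intermediate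
8 | lithium enolate of 7 (C11=C12–OLi) | [Li+].[O-]C1=C[C@@H]2CCCC=C[C@@H]2O1 | intermediate (not isolated)
9 | (11S)-11-methyl allylic lactone (methyl cis to H-7) | O=C1[C@@H](C)[C@@H]2CCCC=C[C@@H]2O1 | intermediate
10 | enone lactone (C10 ketone, C1=C5, 6,12-lactone) | O=C1[C@@H](C)[C@@H]2CCC(=O)C=C[C@@H]2O1 | intermediate
11 | lithium enolate (C10–OLi, C1=C10) bearing the 5α-isopropenyl group | O=C1[C@@H](C)[C@@H]2CCC([O-])=C[C@@H](C(C)=C)[C@@H]2O1.[Li+] | intermediate (not isolated)
12 | 1β-allyl-5α-isopropenyl-10-oxo lactone | O=C1[C@@H](C)[C@@H]2CCC(=O)[C@H](CC=C)[C@@H](C(C)=C)[C@@H]2O1 | intermediate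
13 | tricyclic keto lactone (trans-fused hydroazulen-10-one, C3=C4 methylcyclopentene, 6,12-lactone) | O=C1[C@@H](C)[C@@H]2CCC(=O)[C@@H]3CC=C(C)[C@H]3[C@@H]2O1 | intermediate
14 | potassium enolate of 13 (C9=C10–OK) | O=C1[C@@H](C)[C@@H]2CC=C([O-])[C@@H]3CC=C(C)[C@H]3[C@@H]2O1.[K+] | intermediate (not isolated)
15 | 9α-hydroxy-10-oxo lactone | O=C1[C@@H](C)[C@@H]2C[C@@H](O)C(=O)[C@@H]3CC=C(C)[C@H]3[C@@H]2O1 | intermediate
16 | 9α-hydroxy-10-methylene lactone | O=C1[C@@H](C)[C@@H]2C[C@@H](O)C(=C)[C@@H]3CC=C(C)[C@H]3[C@@H]2O1 | intermediate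
17 | lactol (C12 hemiacetal of 16, anomer mixture) | OC1[C@@H](C)[C@@H]2C[C@@H](O)C(=C)[C@@H]3CC=C(C)[C@H]3[C@@H]2O1 | intermediate
18 | allyl triol (6β,9α,12S-triol, C12 allyl) | C=C1[C@H](O)C[C@@H]([C@H](C)[C@H](CC=C)O)[C@@H](O)[C@@H]2C(C)=CC[C@@H]12 | intermediate
19 | prenyl triol (9,12-dideacetyl target) | C=C1[C@H](O)C[C@@H]([C@H](C)[C@H](CC=C(C)C)O)[C@@H](O)[C@@H]2C(C)=CC[C@@H]12 | intermediate
20 | target, (1R,5S,6R,7S,9R,11S,12S) in the numbering above | C=C1[C@H](OC(C)=O)C[C@@H]([C@H](C)[C@H](CC=C(C)C)OC(C)=O)[C@@H](O)[C@@H]2C(C)=CC[C@@H]12 | target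

Total step count: 14. Longest linear sequence: 14 steps (fully linear, no protecting groups).

Steps most likely to fail

Step 7. The electron-rich cuprate may expel the γ-acyloxy (lactone) oxygen by electron transfer or SN2′ attack instead of adding, or the enolate may equilibrate before C-allylation. The fallback sets out from 9 and comes back at 13, and takes the lactone out of play before the enone is made. Aminolysis of 9 with Me(MeO)NH·HCl/Me3Al should give the hydroxy Weinreb amide F1, and silylation (TBSOTf, 2,6-lutidine) the silyl ether F2. Allylic oxidation as in step 6 should give the γ-silyloxy enone F3, a substrate class on which cuprates add anti to the silyloxy group without elimination. Addition and allylation as in step 7 should give the allyl isopropenyl ketone F4, and ring-closing metathesis the hydroazulenone amide F5. HF·pyridine followed by catalytic TsOH should remove the silyl group and reclose the γ-lactone to 13.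

Step 9. Oxygen transfer to the enolate may show poor or reversed facial selectivity. The fallback sets out from 13 and comes back at 16, and sets C9 by hydride delivery instead of oxygen delivery. The 9β-hydroxy ketone F6 from the hydroxylation is methylenated as in step 10 to the 9β-hydroxy methylene lactone F7 and oxidised with MnO2 to the α-methylene ketone F8. Luche reduction (NaBH4, CeCl3, MeOH) should then deliver hydride on the face the oxidant preferred and leave the 9α-alcohol 16.

Step 10. Methylenation of the hindered ketone may stall, or the free hydroxyl bound to titanium may cause α-ketol isomerisation. The fallback sets out from 15 and comes back at 16 by protecting, olefinating with a different reagent class and releasing. TESCl/imidazole should give the silyl ether F9, salt-free Wittig methylenation (Ph3P=CH2, THF) the methylene silyl ether F10, and TBAF returns 16.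

Further compounds
F1 | step 7 | hydroxy Weinreb amide from ring-opening of 9 (free 6β-OH, C1=C5, 11S) | CON(C)C(=O)[C@@H](C)[C@@H]1CCCC=C[C@@H]1O
F2 | step 7 | 6-O-tert-butyldimethylsilyl ether of F1 | CON(C)C(=O)[C@@H](C)[C@@H]1CCCC=C[C@@H]1O[Si](C)(C)C(C)(C)C
F3 | step 7 | γ-silyloxy enone (C10 ketone, C1=C5) from F2 | CON(C)C(=O)[C@@H](C)[C@@H]1CCC(=O)C=C[C@@H]1O[Si](C)(C)C(C)(C)C
F4 | step 7 | 1β-allyl-5α-isopropenyl ketone from F3 | CON(C)C(=O)[C@@H](C)[C@@H]1CCC(=O)[C@H](CC=C)[C@@H](C(C)=C)[C@@H]1O[Si](C)(C)C(C)(C)C
F5 | step 7 | trans-fused hydroazulen-10-one Weinreb amide with 6-OTBS (metathesis product of F4) | CON(C)C(=O)[C@@H](C)[C@@H]1CCC(=O)[C@@H]2CC=C(C)[C@H]2[C@@H]1O[Si](C)(C)C(C)(C)C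
F6 | step 9 | 9β-hydroxy-10-oxo lactone (C9 epimer of 15) | O=C1[C@@H](C)[C@@H]2C[C@H](O)C(=O)[C@@H]3CC=C(C)[C@H]3[C@@H]2O1
F7 | step 9 | 9β-hydroxy-10-methylene lactone (C9 epimer of 16) | O=C1[C@@H](C)[C@@H]2C[C@H](O)C(=C)[C@@H]3CC=C(C)[C@H]3[C@@H]2O1
F8 | step 9 | 9-oxo-10-methylene lactone (α-methylene ketone) | O=C1[C@@H](C)[C@@H]2CC(=O)C(=C)[C@@H]3CC=C(C)[C@H]3[C@@H]2O1
F9 | step 10 | 9-O-triethylsilyl ether of 15 | O=C1[C@@H](C)[C@@H]2C[C@@H](O[Si](CC)(CC)CC)C(=O)[C@@H]3CC=C(C)[C@H]3[C@@H]2O1
F10 | step 10 | 9-O-triethylsilyl ether of 16 | O=C1[C@@H](C)[C@@H]2C[C@@H](O[Si](CC)(CC)CC)C(=C)[C@@H]3CC=C(C)[C@H]3[C@@H]2O1
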